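The 11-membered ring is closed between ring methylene C10 and the quaternary gem-dimethyl carbon C11, the neighbour of the acetoxy-bearing carbon C1. With C1 held at the ketone level, C11 is the α'-carbon of a (Z)-enone: kinetic deprotonation gives a tetrasubstituted lithium enolate that C-alkylates a primary iodide at the other chain end, forming the carbocycle and the quaternary centre in one operation, while the E C6=C7 alkene rules out smaller rings. The acyclic iodo isopropyl enone comes from 5-chloropent-1-yne, oxirane and methyl propiolate; C4 is set by asymmetric alkynylation, the Z alkene by cuprate syn-addition, C1 by late CBS reduction.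

Key step: step 8

Remark on numbering: ring atoms are C1 (acetoxy or carbonyl carbon), C2=C3(CH3), C4 (oxygen-bearing carbon), C5, C6=C7(CH3), C8 to C10, C11 = C(CH3)2; acyclic intermediates carry their own chain locants.
Assumption (step 3): (S,S)-ProPhenol/Me2Zn is taken to deliver the (R)-carbinol; if the facial sense is the opposite, the (R,R)-ligand is used instead.
Assumption (step 9): in the CBS complex the fully substituted C11 side is taken as the large group and the alkenyl side as the small one.

Step 1
Reactants: 1 5-chloropent-1-yne; 2 oxirane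
Product: 5 (3E)-7-chloro-4-methylhept-3-en-1-ol, via alkenylalane 3 (not isolated), via lithium alkenylalanate 4 (not isolated)
Conditions: AlMe3 (2.5 equiv), Cp2ZrCl2 (0.25 equiv), CH2Cl2, 0 to 23 °C; then n-BuLi, hexane/THF, −78 to 0 °C; then oxirane, −78 to 23 °C; aq. HCl
Reagents that add atoms: trimethylaluminium, C[Al](C)C
Why: Negishi zirconium-catalysed carboalumination adds CH3–Al syn across the terminal alkyne (methyl to the internal carbon), which fixes the E C6=C7 geometry, and the derived alkenylalanate opens oxirane with retention of the alkene configuration.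

Step 2
Reactants: 5 (3E)-7-chloro-4-methylhept-3-en-1-ol
Product: 6 (3E)-7-chloro-4-methylhept-3-enal
Conditions: Dess–Martin periodinane, NaHCO3, CH2Cl2, 0 °C; crude aldehyde used at once
Reagents that add atoms: none
Why: Dess–Martin oxidation under buffered, non-basic conditions should give the β,γ-unsaturated aldehyde without migration of the trisubstituted alkene into conjugation.

Step 3
Reactants: 6 (3E)-7-chloro-4-methylhept-3-enal; 7 methyl propiolate
Product: 8 methyl (4R,6E)-10-chloro-4-hydroxy-7-methyldec-6-en-2-ynoate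
Conditions: (S,S)-ProPhenol (20 mol %), Me2Zn (3 equiv), Ph3P=O (40 mol %), toluene, 4 °C, slow addition of 6; aq. NH4Cl
Reagents that add atoms: none
Why: Trost zinc–ProPhenol asymmetric alkynylation, in which the zinc alkynylide of methyl propiolate adds to one aldehyde face inside the chiral dinuclear zinc pocket and so sets C4 as R, while slow addition limits enolisation of the aldehyde.

Step 4
Reactants: 8 methyl (4R,6E)-10-chloro-4-hydroxy-7-methyldec-6-en-2-ynoate
Product: 9 methyl (4R,6E)-4-[(tert-butyldimethylsilyl)oxy]-10-chloro-7-methyldec-6-en-2-ynoate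
Conditions: TBSOTf, 2,6-lutidine, CH2Cl2, −78 °C
Reagents that add atoms: tert-butyldimethylsilyl trifluoromethanesulfonate, CC(C)(C)[Si](C)(C)OS(=O)(=O)C(F)(F)F
Why: low-temperature silylation protects the propargylic alcohol without amine conjugate addition to the ynoate and blocks later lactonisation of the Z-enoate to a butenolide.

Step 5
Reactants: 9 methyl (4R,6E)-4-[(tert-butyldimethylsilyl)oxy]-10-chloro-7-methyldec-6-en-2-ynoate
Product: 10 methyl (2Z,4R,6E)-4-[(tert-butyldimethylsilyl)oxy]-10-chloro-3,7-dimethyldeca-2,6-dienoate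
Conditions: Me2CuLi (from CuI and MeLi), THF, −78 °C; quench at −78 °C with MeOH then aq. NH4Cl
Reagents that add atoms: lithium dimethylcuprate, [Li+].C[Cu-]C
Why: organocuprate conjugate addition to the ynoate is a syn carbocupration, and protonation of the configurationally stable alkenylcopper at −78 °C leaves CH3 and H cis, so the ester carbon and C4 end up cis (2Z); the alkyl chloride is inert at this temperature.

Step 6
Reactants: 10 methyl (2Z,4R,6E)-4-[(tert-butyldimethylsilyl)oxy]-10-chloro-3,7-dimethyldeca-2,6-dienoate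
Product: 12 (4Z,6R,8E)-6-[(tert-butyldimethylsilyl)oxy]-12-chloro-2,5,9-trimethyldodeca-4,8-dien-3-one, via Weinreb amide 11 (not isolated)
Conditions: MeNH(OMe)·HCl (1.5 equiv), iPrMgCl (3 equiv), THF, −20 °C; then iPrMgCl (3 equiv), 0 to 23 °C; aq. NH4Cl
Reagents that add atoms: isopropylmagnesium chloride, CC(C)[Mg]Cl; N,O-dimethylhydroxylamine hydrochloride, CNOC.Cl (its atoms are kept in 11 only)
Why: one-pot Weinreb ketone synthesis, in which the magnesium amide converts the ester into amide 11 and the chelated adduct of 11 with iPrMgCl releases the isopropyl ketone only on work-up, so neither over-addition nor Z/E scrambling is expected.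

Step 7
Reactants: 12 (4Z,6R,8E)-6-[(tert-butyldimethylsilyl)oxy]-12-chloro-2,5,9-trimethyldodeca-4,8-dien-3-one
Product: 13 (4Z,6R,8E)-6-[(tert-butyldimethylsilyl)oxy]-12-iodo-2,5,9-trimethyldodeca-4,8-dien-3-one
Conditions: NaI (5 equiv), NaHCO3, acetone, 56 °C
Reagents that add atoms: sodium iodide, [Na+].[I-]
Why: Finkelstein halide exchange (SN2, driven by precipitation of NaCl) turns the unreactive chloride into the iodide needed for ring closure and leaves the enone and the silyl ether untouched.

Step 8
Reactants: 13 (4Z,6R,8E)-6-[(tert-butyldimethylsilyl)oxy]-12-iodo-2,5,9-trimethyldodeca-4,8-dien-3-one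
Product: 15 (2Z,4R,6E)-4-[(tert-butyldimethylsilyl)oxy]-3,7,11,11-tetramethylcycloundeca-2,6-dien-1-one, via lithium enolate 14 (not isolated)
Conditions: LiN(iPr)2 (1.1 equiv), THF (0.002 M), −78 °C, 1 h; then DMPU (10 vol %), −78 to 23 °C, 16 h
Reagents that add atoms: none
Why: Kinetic deprotonation of the tertiary α'-C–H of the isopropyl ketone gives the cross-conjugated tetrasubstituted lithium enolate 14, whose carbon terminus (C11) displaces the primary iodide at C10 in an intramolecular SN2 reaction. The closest known reaction types are the C-alkylation of kinetic α'-enolates of enones and the carbanion-alkylation macrocyclisations used for 11-membered humulane rings. The single ring closed is the 11-membered carbocycle, formed in an 11-exo-tet mode. No stereocentre is created, because the new quaternary carbon carries two identical methyl groups, and C4 is a spectator. The step needs α' over γ regiochemistry, C- over O-alkylation and ring closure over oligomerisation; the first is secured by kinetic enolisation with a slight excess of base and by the fact that C-alkylation through the extended dienolate would need 7- or 9-membered rings containing the E C6=C7 double bond, the second by the lithium counter-ion with the soft iodide, the third by high dilution. The Z C2=C3 enone and the E C6=C7 alkene leave only six freely rotating ring bonds, which should favour closure.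

Step 9
Reactants: 15 (2Z,4R,6E)-4-[(tert-butyldimethylsilyl)oxy]-3,7,11,11-tetramethylcycloundeca-2,6-dien-1-one
Product: 16 (1S,2Z,4R,6E)-4-[(tert-butyldimethylsilyl)oxy]-3,7,11,11-tetramethylcycloundeca-2,6-dien-1-ol
Conditions: (R)-2-methyl-CBS-oxazaborolidine (0.5 equiv), catecholborane (2 equiv), toluene, −78 to −40 °C; MeOH, aq. NaOH
Reagents that add atoms: none
Why: Corey–Bakshi–Shibata reduction delivers hydride 1,2 to the enone inside the catalyst–ketone complex, and with the quaternary C11 side as the large group the (R)-catalyst should set C1 as S; conjugate reduction is disfavoured by the β,β-disubstituted enone.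

Step 10
Reactants: 16 (1S,2Z,4R,6E)-4-[(tert-butyldimethylsilyl)oxy]-3,7,11,11-tetramethylcycloundeca-2,6-dien-1-ol
Product: 17 (1S,2Z,4R,6E)-4-[(tert-butyldimethylsilyl)oxy]-3,7,11,11-tetramethylcycloundeca-2,6-dien-1-yl acetate
Conditions: Ac2O, DMAP, pyridine, CH2Cl2, 23 °C
Reagents that add atoms: acetic anhydride, CC(=O)OC(C)=O
Why: DMAP-catalysed acetylation should acylate the hindered allylic alcohol at oxygen with retention at C1.

Step 11
Reactants: 17 (1S,2Z,4R,6E)-4-[(tert-butyldimethylsilyl)oxy]-3,7,11,11-tetramethylcycloundeca-2,6-dien-1-yl acetate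
Product: 18 (1S,2Z,4R,6E)-4-hydroxy-3,7,11,11-tetramethylcycloundeca-2,6-dien-1-yl acetate
Conditions: HF·pyridine, pyridine, THF, 0 to 23 °C
Reagents that add atoms: none
Why: fluoride cleavage of the secondary silyl ether under buffered, weakly acidic conditions should avoid the base-induced 1,4-acetyl migration across the Z alkene.

Step 12
Reactants: 18 (1S,2Z,4R,6E)-4-hydroxy-3,7,11,11-tetramethylcycloundeca-2,6-dien-1-yl acetate; 19 4-acetoxybenzoyl chloride
Product: 20 (1S,2Z,4R,6E)-1-acetoxy-3,7,11,11-tetramethylcycloundeca-2,6-dien-4-yl 4-acetoxybenzoate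
Conditions: Et3N, DMAP (0.1 equiv), CH2Cl2, 0 to 23 °C
Reagents that add atoms: none
Why: acylation of the C4 hydroxyl by the acid chloride under nucleophilic catalysis proceeds with retention at C4, and the phenol stays masked as its acetate.

Step 13
Reactants: 20 (1S,2Z,4R,6E)-1-acetoxy-3,7,11,11-tetramethylcycloundeca-2,6-dien-4-yl 4-acetoxybenzoate
Product: 21 (1S,2Z,4R,6E)-1-acetoxy-3,7,11,11-tetramethylcycloundeca-2,6-dien-4-yl 4-hydroxybenzoate (CNP0246761.2)
Conditions: pyrrolidine (2 equiv), MeCN, 0 to 23 °C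
Reagents that add atoms: none
Why: chemoselective aminolysis, since the aryl acetate is an activated ester and should be cleaved far faster than the hindered alkyl acetate at C1 or the alkyl benzoate at C4.

Compound list
1 | 5-chloropent-1-yne | C#CCCCCl | starting material
2 | oxirane (ethylene oxide) | C1CO1 | starting material
3 | [(1E)-5-chloro-2-methylpent-1-en-1-yl]dimethylaluminium | C[Al](C)/C=C(\C)CCCCl | intermediate
4 | lithium butyl[(1E)-5-chloro-2-methylpent-1-en-1-yl]dimethylaluminate | [Li+].CCCC[Al-](C)(C)/C=C(\C)CCCCl | intermediate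
5 | (3E)-7-chloro-4-methylhept-3-en-1-ol | OCC/C=C(\C)CCCCl | intermediate
6 | (3E)-7-chloro-4-methylhept-3-enal | O=CC/C=C(\C)CCCCl | intermediate
7 | methyl propiolate | COC(=O)C#C | starting material
8 | methyl (4R,6E)-10-chloro-4-hydroxy-7-methyldec-6-en-2-ynoate | COC(=O)C#C[C@H](O)C/C=C(\C)CCCCl | intermediate
9 | methyl (4R,6E)-4-[(tert-butyldimethylsilyl)oxy]-10-chloro-7-methyldec-6-en-2-ynoate | COC(=O)C#C[C@H](O[Si](C)(C)C(C)(C)C)C/C=C(\C)CCCCl | intermediate
10 | methyl (2Z,4R,6E)-4-[(tert-butyldimethylsilyl)oxy]-10-chloro-3,7-dimethyldeca-2,6-dienoate | COC(=O)/C=C(/C)[C@H](O[Si](C)(C)C(C)(C)C)C/C=C(\C)CCCCl | intermediate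
11 | (2Z,4R,6E)-4-[(tert-butyldimethylsilyl)oxy]-10-chloro-N-methoxy-N,3,7-trimethyldeca-2,6-dienamide | CON(C)C(=O)/C=C(/C)[C@H](O[Si](C)(C)C(C)(C)C)C/C=C(\C)CCCCl | intermediate
12 | (4Z,6R,8E)-6-[(tert-butyldimethylsilyl)oxy]-12-chloro-2,5,9-trimethyldodeca-4,8-dien-3-one | CC(C)C(=O)/C=C(/C)[C@H](O[Si](C)(C)C(C)(C)C)C/C=C(\C)CCCCl | intermediate
13 | (4Z,6R,8E)-6-[(tert-butyldimethylsilyl)oxy]-12-iodo-2,5,9-trimethyldodeca-4,8-dien-3-one | CC(C)C(=O)/C=C(/C)[C@H](O[Si](C)(C)C(C)(C)C)C/C=C(\C)CCCI | intermediate
14 | lithium (4Z,6R,8E)-6-[(tert-butyldimethylsilyl)oxy]-12-iodo-2,5,9-trimethyldodeca-2,4,8-trien-3-olate | [Li]OC(=C(C)C)/C=C(/C)[C@H](O[Si](C)(C)C(C)(C)C)C/C=C(\C)CCCI | intermediate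
15 | (2Z,4R,6E)-4-[(tert-butyldimethylsilyl)oxy]-3,7,11,11-tetramethylcycloundeca-2,6-dien-1-one | O=C1/C=C(/C)[C@H](O[Si](C)(C)C(C)(C)C)C/C=C(\C)CCCC1(C)C | intermediate
16 | (1S,2Z,4R,6E)-4-[(tert-butyldimethylsilyl)oxy]-3,7,11,11-tetramethylcycloundeca-2,6-dien-1-ol | O[C@H]1/C=C(/C)[C@H](O[Si](C)(C)C(C)(C)C)C/C=C(\C)CCCC1(C)C | intermediate
17 | (1S,2Z,4R,6E)-4-[(tert-butyldimethylsilyl)oxy]-3,7,11,11-tetramethylcycloundeca-2,6-dien-1-yl acetate | CC(=O)O[C@H]1/C=C(/C)[C@H](O[Si](C)(C)C(C)(C)C)C/C=C(\C)CCCC1(C)C | intermediate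
18 | (1S,2Z,4R,6E)-4-hydroxy-3,7,11,11-tetramethylcycloundeca-2,6-dien-1-yl acetate | CC(=O)O[C@H]1/C=C(/C)[C@H](O)C/C=C(\C)CCCC1(C)C | intermediate
19 | 4-acetoxybenzoyl chloride | CC(=O)Oc1ccc(cc1)C(Cl)=O | starting material
20 | (1S,2Z,4R,6E)-1-acetoxy-3,7,11,11-tetramethylcycloundeca-2,6-dien-4-yl 4-acetoxybenzoate | CC(=O)O[C@H]1/C=C(/C)[C@H](OC(=O)c2ccc(OC(C)=O)cc2)C/C=C(\C)CCCC1(C)C | intermediate
21 | (1S,2Z,4R,6E)-1-acetoxy-3,7,11,11-tetramethylcycloundeca-2,6-dien-4-yl 4-hydroxybenzoate | CC(=O)O[C@H]1/C=C(/C)[C@H](OC(=O)c2ccc(O)cc2)C/C=C(\C)CCCC1(C)C | target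

Total step count: 13. Longest linear sequence: 13 steps, from 5-chloropent-1-yne (1) to 21.

Steps most likely to fail

Step 8 (macrocyclising C-alkylation). The slow closure of the medium ring at a fully substituted enolate carbon may be outrun by intermolecular alkylation (oligomers), by O-alkylation to the isomeric 11-membered enol ether, or by proton transfer that equilibrates the enolate. The fallback forms the same C10–C11 bond by an aldol-type closure. It sets out from iodo ketone 13: kinetic enolisation with LiN(iPr)2 and trapping with TBSOTf should give the silyl dienol ether F1; Kornblum–Ganem oxidation of the primary iodide (Me3NO, DMSO, 23 °C) should give the aldehyde F2; intramolecular Mukaiyama aldol addition (BF3·OEt2, CH2Cl2, −78 °C, high dilution) should give the macrocyclic β-hydroxy ketone F3 as C10 epimers; 1,1'-thiocarbonyldiimidazole should give the imidazolyl thiocarbonate F4; Barton–McCombie deoxygenation (Bu3SnH, AIBN, toluene, 80 °C) comes back to the route at enone 15.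

Step 9 (CBS reduction). The conformation of the macrocycle may override the catalyst, so that hydride arrives mainly on the wrong face of the C1 carbonyl, or with poor facial selectivity. The fallback sets out from enone 15: a substrate-controlled Luche reduction (NaBH4, CeCl3·7H2O, MeOH) should give the C1-epimeric (1R)-alcohol F5, and Mitsunobu inversion with acetic acid (PPh3, DIAD, toluene) should deliver the (1S)-acetate directly, coming back to the route at 17.

Step 3 (asymmetric alkynylation). Enolisation of the β,γ-unsaturated aldehyde (self-aldol, alkene migration into conjugation) and erosion of enantioselectivity with an unbranched aldehyde may lower yield and optical purity. The fallback sets the C4 centre by asymmetric reduction instead of asymmetric addition. It sets out from aldehyde 6: lithium (trimethylsilyl)acetylide (THF, −78 °C) should give the racemic propargylic alcohol F6; Dess–Martin oxidation should give the ynone F7; Noyori asymmetric transfer hydrogenation with RuCl(p-cymene)[(R,R)-TsDPEN] in 2-propanol should give the (R)-propargylic alcohol F8; TBSOTf and 2,6-lutidine should give the silyl ether F9; K2CO3 in methanol should remove the alkynyl silyl group to give the terminal alkyne F10; n-BuLi followed by methyl chloroformate comes back to the route at ynoate 9.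

Further compounds
F1 | step 8 | tert-butyl{[(4Z,6R,8E)-6-[(tert-butyldimethylsilyl)oxy]-12-iodo-2,5,9-trimethyldodeca-2,4,8-trien-3-yl]oxy}dimethylsilane | CC(C)=C(O[Si](C)(C)C(C)(C)C)/C=C(/C)[C@H](O[Si](C)(C)C(C)(C)C)C/C=C(\C)CCCI
F2 | step 8 | (4E,7R,8Z)-7,10-bis[(tert-butyldimethylsilyl)oxy]-4,8,11-trimethyldodeca-4,8,10-trienal | CC(C)=C(O[Si](C)(C)C(C)(C)C)/C=C(/C)[C@H](O[Si](C)(C)C(C)(C)C)C/C=C(\C)CCC=O
F3 | step 8 | (2Z,4R,6E)-4-[(tert-butyldimethylsilyl)oxy]-10-hydroxy-3,7,11,11-tetramethylcycloundeca-2,6-dien-1-one (C10 epimers) | O=C1/C=C(/C)[C@H](O[Si](C)(C)C(C)(C)C)C/C=C(\C)CCC(O)C1(C)C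
F4 | step 8 | O-[(3E,6R,7Z)-6-[(tert-butyldimethylsilyl)oxy]-3,7,10,10-tetramethyl-9-oxocycloundeca-3,7-dien-1-yl] 1H-imidazole-1-carbothioate | O=C1/C=C(/C)[C@H](O[Si](C)(C)C(C)(C)C)C/C=C(\C)CCC(OC(=S)n2ccnc2)C1(C)C
F5 | step 9 | (1R,2Z,4R,6E)-4-[(tert-butyldimethylsilyl)oxy]-3,7,11,11-tetramethylcycloundeca-2,6-dien-1-ol | O[C@@H]1/C=C(/C)[C@H](O[Si](C)(C)C(C)(C)C)C/C=C(\C)CCCC1(C)C
F6 | step 3 | (5E)-9-chloro-6-methyl-1-(trimethylsilyl)non-5-en-1-yn-3-ol (racemic) | C[Si](C)(C)C#CC(O)C/C=C(\C)CCCCl
F7 | step 3 | (5E)-9-chloro-6-methyl-1-(trimethylsilyl)non-5-en-1-yn-3-one | C[Si](C)(C)C#CC(=O)C/C=C(\C)CCCCl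
F8 | step 3 | (3R,5E)-9-chloro-6-methyl-1-(trimethylsilyl)non-5-en-1-yn-3-ol | C[Si](C)(C)C#C[C@H](O)C/C=C(\C)CCCCl
F9 | step 3 | tert-butyl{[(3R,5E)-9-chloro-6-methyl-1-(trimethylsilyl)non-5-en-1-yn-3-yl]oxy}dimethylsilane | C[Si](C)(C)C#C[C@H](O[Si](C)(C)C(C)(C)C)C/C=C(\C)CCCCl
F10 | step 3 | tert-butyl{[(3R,5E)-9-chloro-6-methylnon-5-en-1-yn-3-yl]oxy}dimethylsilane | C#C[C@H](O[Si](C)(C)C(C)(C)C)C/C=C(\C)CCCCl
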